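The disconnection opens ring A of the flavonol at the C4a–C5 bond (the same as C4a–C8a by symmetry), which unfolds it into a linear triketo ester. The key step exploits the alternating oxygens on C5, C7 and C8a around the acyl-bearing C4a of ring A. A magnesium-templated intramolecular Claisen condensation closes the carbocycle and aromatises it in one operation, giving the phloroglucinol ketone with ring B and the C3 oxygen already in place. Its precursor is a methyl 3,5,7-trioxonon-8-enoate ending in a Z α-benzyloxy-3,4-bis(benzyloxy)styryl unit, released from a dioxinone just before use. Oxidative closure of ring C, hydrogenolysis and sulfation of all but the chelated 5-hydroxyl complete the route.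

Key step: step 5

Assumption: the target is drawn as the free tetrakis(hydrogen sulfate), so the last step releases it from its ammonium salt by cold proton exchange; the salt is the form to store.

Remark: in every α-benzyloxycinnamoyl compound below, Z means aryl and benzyloxy on the same side (aryl trans to the carbonyl carbon). The triketo ester is made as the methyl ester under neutral conditions, matched to the methoxide base, and is not chromatographed.

Step 1
Reactants: 1 3,4-bis(benzyloxy)benzaldehyde; 2 methyl 2-(benzyloxy)acetate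
Product: 4 (Z)-2-(benzyloxy)-3-[3,4-bis(benzyloxy)phenyl]prop-2-enoic acid, via methyl ester 3 (not isolated)
Conditions: NaOMe, MeOH/THF, 0 °C to reflux; then 2 M aq NaOH, 60 °C; then 1 M HCl, 0 °C
Reagents that add atoms: sodium hydroxide (aqueous), [Na+].[OH-]
Why: Claisen–Schmidt-type aldol condensation of the ester enolate with the non-enolisable aldehyde and E1cB loss of water give the thermodynamically preferred Z enol ether, and saponification in the same pot should deliver the crystalline acid with benzyl and enol ethers untouched by base.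

Step 2
Reactants: 5 2,2,6-trimethyl-4H-1,3-dioxin-4-one
Product: 6 2,2-dimethyl-6-(2-oxopropyl)-4H-1,3-dioxin-4-one
Conditions: 5 (2 equiv), LiN(SiMe3)2 (2 equiv), THF, −78 °C; AcCl (1 equiv), −78 to −20 °C; then 1 M HCl
Reagents that add atoms: acetyl chloride, CC(=O)Cl
Why: Deprotonation of the C6 methyl group gives the lithium dienolate of the vinylogous ester, which undergoes Claisen-type γ-C-acylation by acetyl chloride, a twofold excess of enolate absorbing the proton of the more acidic product.

Step 3
Reactants: 4 (Z)-2-(benzyloxy)-3-[3,4-bis(benzyloxy)phenyl]prop-2-enoic acid; 6 2,2-dimethyl-6-(2-oxopropyl)-4H-1,3-dioxin-4-one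
Product: 8 6-[(5Z)-5-(benzyloxy)-6-[3,4-bis(benzyloxy)phenyl]-2,4-dioxohex-5-en-1-yl]-2,2-dimethyl-4H-1,3-dioxin-4-one, via acyl imidazole 7 (not isolated)
Conditions: 4, CDI, THF, rt; 6 (3.3 equiv), LiN(i-Pr)2 (6.6 equiv), THF, −78 °C, then the solution of 7, −78 to −30 °C; then 1 M HCl to pH 3
Reagents that add atoms: none
Why: CDI activates the acid as its acyl imidazole, and the dilithium dianion of the β-keto dioxinone undergoes Claisen-type C-acylation at its terminal, most basic carbon (the regiochemistry of β-keto ester dianions), the excess dianion absorbing the protons of liberated imidazole and of the more acidic product while the hindered, electron-rich enoyl unit resists conjugate addition.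

Step 4
Reactants: 8 6-[(5Z)-5-(benzyloxy)-6-[3,4-bis(benzyloxy)phenyl]-2,4-dioxohex-5-en-1-yl]-2,2-dimethyl-4H-1,3-dioxin-4-one
Product: 10 methyl (Z)-8-(benzyloxy)-9-[3,4-bis(benzyloxy)phenyl]-3,5,7-trioxonon-8-enoate, via acylketene 9 (not isolated)
Conditions: MeOH (10 equiv), PhMe, 110 °C, sealed tube; concentrate, use crude at once
Reagents that add atoms: methanol, CO
Why: Thermal retro-hetero-Diels–Alder fragmentation of the dioxinone expels acetone and leaves an acylketene that methanol traps as the methyl β-keto ester under neutral conditions, so the open chain should survive until base is added.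

Step 5
Reactants: 10 methyl (Z)-8-(benzyloxy)-9-[3,4-bis(benzyloxy)phenyl]-3,5,7-trioxonon-8-enoate
Product: 11 (Z)-2-(benzyloxy)-3-[3,4-bis(benzyloxy)phenyl]-1-(2,4,6-trihydroxyphenyl)prop-2-en-1-one
Conditions: Mg(OMe)2 (5 equiv), MeOH, 25 to 50 °C; then cold 1 M HCl
Reagents that add atoms: none
Why: Mg(OMe)2 turns the triketo ester into a polyenolate in which divalent magnesium chelates the 1,3-dicarbonyl units and bends the chain into a U, so that the C6 carbanion (between the C5 and C7 ketones, the future C4a) adds to the C1 ester carbonyl, methoxide is expelled and three enolisations aromatise the new ring. The closest known reaction type is the magnesium alkoxide-mediated intramolecular Claisen (Dieckmann-type) cyclisation of 3,5,7-triketo esters to acylphloroglucinols, the laboratory counterpart of the chalcone synthase fold. Ring A, the only ring formed, closes in a 6-(enolendo)-exo-trig mode through the C4a–C5 bond, the C5–C6 enolate bond lying inside the new ring and the ester carbonyl outside it. No stereocentre is created and the Z enol ether is a spectator. The selectivity needed is Claisen folding (C6 onto C1) over aldol folding (C2 onto C7) and over O-cyclisation to pyrones. It is secured by the C7 carbonyl, which is cross-conjugated to an electron-rich styrene, carries a donating α-benzyloxy group and is hindered, hence a poor aldol acceptor, while the methyl ester matched to methoxide in methanol stays a good acyl acceptor and magnesium keeps the enolate oxygens tied up.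

Step 6
Reactants: 11 (Z)-2-(benzyloxy)-3-[3,4-bis(benzyloxy)phenyl]-1-(2,4,6-trihydroxyphenyl)prop-2-en-1-one
Product: 13 3-(benzyloxy)-2-[3,4-bis(benzyloxy)phenyl]-5,7-dihydroxy-4H-chromen-4-one, via 3-O-benzyl flavanone 12 (not isolated)
Conditions: I2 (10 mol%), DMSO, 120 °C
Reagents that add atoms: none
Why: Iodine/DMSO oxidative cyclisation of a 2'-hydroxychalcone, in which 6-endo oxa-Michael addition of either equivalent ortho hydroxyl gives the flavanone, α-iodination at C3 and loss of HI give the chromone, and DMSO reoxidises iodide so that iodine stays catalytic and any flavanone carried over from step 5 converges.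

Step 7
Reactants: 13 3-(benzyloxy)-2-[3,4-bis(benzyloxy)phenyl]-5,7-dihydroxy-4H-chromen-4-one
Product: 14 quercetin, 2-(3,4-dihydroxyphenyl)-3,5,7-trihydroxy-4H-chromen-4-one
Conditions: H2 (1 atm), 10% Pd/C, THF/MeOH, rt
Reagents that add atoms: none
Why: Catalytic hydrogenolysis of the three benzyl ethers over zerovalent palladium on carbon is standard for benzylated flavonols, whose tetrasubstituted, vinylogous-ester C2–C3 double bond and carbonyl should not be reduced at one atmosphere.

Step 8
Reactants: 14 quercetin, 2-(3,4-dihydroxyphenyl)-3,5,7-trihydroxy-4H-chromen-4-one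
Product: 15 quercetin 3,7,3',4'-tetra-O-sulfate, 2-[3,4-bis(sulfooxy)phenyl]-5-hydroxy-3,7-bis(sulfooxy)-4H-chromen-4-one
Conditions: SO3·NEt3 (16 equiv), DMA, 65 °C; then strong-acid cation-exchange resin (H+ form), H2O, 0 °C; freeze-dry
Reagents that add atoms: sulfur trioxide–triethylamine complex, CC[N+](CC)(CC)S(=O)(=O)[O-]
Why: O-Sulfonation of the phenols and the enolic 3-hydroxyl by an amine–sulfur trioxide complex should stop at the tetrasulfate because the 5-hydroxyl is held in a hydrogen bond to the C4 carbonyl and is the least nucleophilic, and cold proton exchange of the ammonium salt gives the acid form.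

Compound list
1 | 3,4-bis(benzyloxy)benzaldehyde | O=Cc1ccc(OCc2ccccc2)c(OCc2ccccc2)c1 | starting material
2 | methyl 2-(benzyloxy)acetate | COC(=O)COCc1ccccc1 | starting material
3 | methyl (Z)-2-(benzyloxy)-3-[3,4-bis(benzyloxy)phenyl]prop-2-enoate | COC(=O)/C(OCc1ccccc1)=C/c1ccc(OCc2ccccc2)c(OCc2ccccc2)c1 | intermediate
4 | (Z)-2-(benzyloxy)-3-[3,4-bis(benzyloxy)phenyl]prop-2-enoic acid | O=C(O)/C(OCc1ccccc1)=C/c1ccc(OCc2ccccc2)c(OCc2ccccc2)c1 | intermediate
5 | 2,2,6-trimethyl-4H-1,3-dioxin-4-one | CC1=CC(=O)OC(C)(C)O1 | starting material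
6 | 2,2-dimethyl-6-(2-oxopropyl)-4H-1,3-dioxin-4-one | CC(=O)CC1=CC(=O)OC(C)(C)O1 | intermediate
7 | (Z)-2-(benzyloxy)-3-[3,4-bis(benzyloxy)phenyl]-1-(1H-imidazol-1-yl)prop-2-en-1-one | O=C(/C(OCc1ccccc1)=C/c1ccc(OCc2ccccc2)c(OCc2ccccc2)c1)n1ccnc1 | intermediate
8 | 6-[(5Z)-5-(benzyloxy)-6-[3,4-bis(benzyloxy)phenyl]-2,4-dioxohex-5-en-1-yl]-2,2-dimethyl-4H-1,3-dioxin-4-one | CC1(C)OC(=O)C=C(CC(=O)CC(=O)/C(OCc2ccccc2)=C/c2ccc(OCc3ccccc3)c(OCc3ccccc3)c2)O1 | intermediate
9 | (8Z)-8-(benzyloxy)-9-[3,4-bis(benzyloxy)phenyl]nona-1,8-diene-1,3,5,7-tetrone (acylketene) | O=C=CC(=O)CC(=O)CC(=O)/C(OCc1ccccc1)=C/c1ccc(OCc2ccccc2)c(OCc2ccccc2)c1 | intermediate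
10 | methyl (Z)-8-(benzyloxy)-9-[3,4-bis(benzyloxy)phenyl]-3,5,7-trioxonon-8-enoate | COC(=O)CC(=O)CC(=O)CC(=O)/C(OCc1ccccc1)=C/c1ccc(OCc2ccccc2)c(OCc2ccccc2)c1 | intermediate
11 | (Z)-2-(benzyloxy)-3-[3,4-bis(benzyloxy)phenyl]-1-(2,4,6-trihydroxyphenyl)prop-2-en-1-one | O=C(c1c(O)cc(O)cc1O)/C(OCc1ccccc1)=C/c1ccc(OCc2ccccc2)c(OCc2ccccc2)c1 | intermediate
12 | 3-(benzyloxy)-2-[3,4-bis(benzyloxy)phenyl]-5,7-dihydroxy-2,3-dihydro-4H-chromen-4-one (racemic mixture of 2,3-cis and 2,3-trans isomers; both centres are erased in the same step) | O=C1c2c(O)cc(O)cc2OC(c2ccc(OCc3ccccc3)c(OCc3ccccc3)c2)C1OCc1ccccc1 | intermediate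
13 | 3-(benzyloxy)-2-[3,4-bis(benzyloxy)phenyl]-5,7-dihydroxy-4H-chromen-4-one (3,3',4'-tri-O-benzylquercetin) | O=c1c(OCc2ccccc2)c(-c2ccc(OCc3ccccc3)c(OCc3ccccc3)c2)oc2cc(O)cc(O)c12 | intermediate
14 | quercetin, 2-(3,4-dihydroxyphenyl)-3,5,7-trihydroxy-4H-chromen-4-one | O=c1c(O)c(-c2ccc(O)c(O)c2)oc2cc(O)cc(O)c12 | intermediate
15 | quercetin 3,7,3',4'-tetra-O-sulfate, 2-[3,4-bis(sulfooxy)phenyl]-5-hydroxy-3,7-bis(sulfooxy)-4H-chromen-4-one | O=c1c(OS(=O)(=O)O)c(-c2ccc(OS(=O)(=O)O)c(OS(=O)(=O)O)c2)oc2cc(OS(=O)(=O)O)cc(O)c12 | target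

Total step count: 8. Longest linear sequence: 7 steps (steps 1, 3, 4, 5, 6, 7, 8); step 2 is a one-step branch that joins at step 3.

Steps most likely to fail

Step 5. The chain may fold in the aldol sense (C2 onto the C7 ketone), lactonise through an enol oxygen onto the ester, or take up methoxide at the enone, so that ring A does not form as the phloroglucinol. The fallback builds the aryl ketone by directed ortho-metalation; it sets out from acid 4 and comes back at 11. Phloroglucinol is protected with MOMCl and i-Pr2NEt as 1,3,5-tris(methoxymethoxy)benzene F1. Acid 4 is converted with CDI and then N,O-dimethylhydroxylamine hydrochloride into the Weinreb amide (Z)-2-(benzyloxy)-3-[3,4-bis(benzyloxy)phenyl]-N-methoxy-N-methylprop-2-enamide F2. Lithiation of F1 between two MOM groups (n-BuLi, THF, 0 °C) and addition to F2 should give (Z)-2-(benzyloxy)-3-[3,4-bis(benzyloxy)phenyl]-1-[2,4,6-tris(methoxymethoxy)phenyl]prop-2-en-1-one F3. Brief HCl in MeOH at 40 °C removes the three MOM groups and gives 11; the captodative enol ether should hydrolyse far more slowly than the acetals.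

Step 3. C-Acylation may stall because the dianion is quenched by proton transfer, or it may add in a conjugate sense or through oxygen. The fallback replaces the hard dianion by a magnesium enolate and a decarboxylation; it sets out from 4 and 5 and comes back at 8. Acid 4 with (COCl)2 and catalytic DMF gives (Z)-2-(benzyloxy)-3-[3,4-bis(benzyloxy)phenyl]prop-2-enoyl chloride F4. The lithium dienolate of 5 is acylated with allyl malonyl chloride to allyl 4-(2,2-dimethyl-4-oxo-4H-1,3-dioxin-6-yl)-3-oxobutanoate F5. With MgCl2 and pyridine in CH2Cl2 at 0 °C the magnesium enolate of F5 is C-acylated by F4 to allyl (Z)-4-(benzyloxy)-5-[3,4-bis(benzyloxy)phenyl]-2-[2-(2,2-dimethyl-4-oxo-4H-1,3-dioxin-6-yl)acetyl]-3-oxopent-4-enoate F6. Pd(PPh3)4 (zerovalent palladium) and morpholine then remove the allyl group, and loss of carbon dioxide gives 8.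

Step 6. Electrophilic iodination of the electron-rich ring A, or loss of benzyl groups induced by HI, may compete with the dehydrogenation. The fallback separates ring closure from oxidation and uses no halogen; it sets out from 11 and comes back at 13. NaOAc in EtOH at reflux isomerises 11 to flavanone 12, which is now isolated, and DDQ in dioxane at reflux dehydrogenates it to 13 by hydride abstraction. This fallback makes no compound outside the list (F0).

Further compounds
F1 | step 5 | 1,3,5-tris(methoxymethoxy)benzene | COCOc1cc(OCOC)cc(OCOC)c1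
F2 | step 5 | (Z)-2-(benzyloxy)-3-[3,4-bis(benzyloxy)phenyl]-N-methoxy-N-methylprop-2-enamide | CON(C)C(=O)/C(OCc1ccccc1)=C/c1ccc(OCc2ccccc2)c(OCc2ccccc2)c1
F3 | step 5 | (Z)-2-(benzyloxy)-3-[3,4-bis(benzyloxy)phenyl]-1-[2,4,6-tris(methoxymethoxy)phenyl]prop-2-en-1-one | COCOc1cc(OCOC)c(C(=O)/C(OCc2ccccc2)=C/c2ccc(OCc3ccccc3)c(OCc3ccccc3)c2)c(OCOC)c1
F4 | step 3 | (Z)-2-(benzyloxy)-3-[3,4-bis(benzyloxy)phenyl]prop-2-enoyl chloride | O=C(Cl)/C(OCc1ccccc1)=C/c1ccc(OCc2ccccc2)c(OCc2ccccc2)c1
F5 | step 3 | allyl 4-(2,2-dimethyl-4-oxo-4H-1,3-dioxin-6-yl)-3-oxobutanoate | C=CCOC(=O)CC(=O)CC1=CC(=O)OC(C)(C)O1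
F6 | step 3 | allyl (Z)-4-(benzyloxy)-5-[3,4-bis(benzyloxy)phenyl]-2-[2-(2,2-dimethyl-4-oxo-4H-1,3-dioxin-6-yl)acetyl]-3-oxopent-4-enoate | C=CCOC(=O)C(C(=O)CC1=CC(=O)OC(C)(C)O1)C(=O)/C(OCc1ccccc1)=C/c1ccc(OCc2ccccc2)c(OCc2ccccc2)c1
F0 | step 6 | none | none
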